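The route rests on disconnecting the carbonyl–methylene bond C1–C2 (longipinane numbering: C1 ketone, C2 methylene, C3 methyl-bearing methine) of the cyclohexanone ring C1–C2–C3–C4–C5–C11. The key step closes this ring by a base-mediated Thorpe-type addition of an acetyl enolate (C3/C2, attached to cyclobutane carbon C4) to a nitrile (C1, attached to cyclobutane carbon C11). It exploits that both cyclobutane methines C4 and C11 are then α to an acceptor: they epimerise, so all four diastereomers of the precursor funnel into one bicyclo[3.1.1] vinylogous amide, whose nitrogen marks C1 as the future ketone. The precursor is a bicyclo[4.1.1]octene built from eucarvone by a 4-exo epoxide opening.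

Key step: step 8

Assumption: eucarvone (1) is taken as a purchasable starting material; otherwise it is two known steps from carvone (HBr, then KOH).
Numbering: tricyclic compounds carry longipinane numbers (C1 ketone, C2, C3, cyclobutane C4–C5–C11–C10, C6 = CMe2, C7–C9 oxygenated, C10 = quaternary C–CH3). Bicyclo[4.1.1]octenes carry their own numbers; their C1, C2, C7 and C8 become longipinane C10, C9, C4 and C11.

Step 1
Reactants: 1 eucarvone
Product: 2 (S)-2,6,6-trimethylcyclohepta-2,4-dien-1-ol
Conditions: (R)-Me-CBS (0.2 equiv), BH3·SMe2, THF, −20 °C; aqueous work-up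
Reagents that add atoms: none
Why: Corey–Bakshi–Shibata reduction, in which the α-methylated dienyl arm should act as the large group so that the (R)-catalyst gives the (S)-carbinol, a relay centre that fixes the absolute configuration of the epoxide made next.

Step 2
Reactants: 2 (S)-2,6,6-trimethylcyclohepta-2,4-dien-1-ol
Product: 3 (1S,2S,3R)-2,3-epoxy-2,6,6-trimethylcyclohept-4-en-1-ol (epoxide cis to the hydroxyl)
Conditions: VO(acac)2 (cat.), t-BuOOH, 2,6-lutidine, CH2Cl2, 0 °C
Reagents that add atoms: tert-butyl hydroperoxide CC(C)(C)OO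
Why: Vanadium-catalysed hydroxyl-directed epoxidation (Sharpless–Michaelson type) should epoxidise only the allylic trisubstituted alkene, on the face of the hydroxyl, which sets both epoxide centres.

Step 3
Reactants: 3 (1S,2S,3R)-2,3-epoxy-2,6,6-trimethylcyclohept-4-en-1-ol
Product: 4 (2R,3R)-2,3-epoxy-2,6,6-trimethylcyclohept-4-en-1-one
Conditions: Dess–Martin periodinane, pyridine, CH2Cl2, 0 °C → rt
Reagents that add atoms: none
Why: Dess–Martin oxidation under buffered conditions should remove the relay carbinol without touching the acid-labile vinyl epoxide, whose two centres now carry the stereochemical information.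

Step 4
Reactants: 4 (2R,3R)-2,3-epoxy-2,6,6-trimethylcyclohept-4-en-1-one; 5 methyl bromoacetate
Product: 6 methyl 2-[(2R,3R)-2,3-epoxy-2,6,6-trimethyl-1-oxocyclohept-4-en-7-yl]acetate (side chain trans to the epoxide oxygen)
Conditions: LiHMDS (1.0 M in THF), THF, −78 °C; then 5, DMPU, −78 → −30 °C
Reagents that add atoms: methyl bromoacetate (5) COC(=O)CBr
Why: Alkylation of the only possible (C7) lithium enolate with a reactive α-bromo ester; the electrophile should enter anti to the epoxide oxygen, and the new centre remains epimerisable.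

Step 5
Reactants: 6 methyl 2-[(2R,3R)-2,3-epoxy-2,6,6-trimethyl-1-oxocyclohept-4-en-7-yl]acetate
Product: 8 methyl 1,5,5-trimethyl-8-oxo-2-(triethylsilyloxy)bicyclo[4.1.1]oct-3-ene-7-carboxylate (silyloxy group anti to C7; C7 epimers), via potassium alkoxide 7 (not isolated)
Conditions: KHMDS (1.1 equiv), THF, −78 → 0 °C; then Et3SiCl, −78 °C → rt
Reagents that add atoms: chlorotriethylsilane CC[Si](Cl)(CC)CC
Why: Intramolecular 4-exo-tet opening of the epoxide by the kinetically formed ester enolate (Stork epoxynitrile-type cyclisation, here with an ester): backside attack at the ketone-activated, methyl-bearing epoxide carbon inverts it to the quaternary bridgehead C1 and leaves the C2 oxygen anti to the new bridge C7, the silyl chloride then caps the alkoxide, and the epimer mixture at C7 does not matter because that centre is epimerisable again in the key step.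

Step 6
Reactants: 8 methyl 1,5,5-trimethyl-8-oxo-2-(triethylsilyloxy)bicyclo[4.1.1]oct-3-ene-7-carboxylate; 9 p-toluenesulfonylmethyl isocyanide (TosMIC)
Product: 10 methyl 8-cyano-1,5,5-trimethyl-2-(triethylsilyloxy)bicyclo[4.1.1]oct-3-ene-7-carboxylate (epimers at C7 and C8)
Conditions: TosMIC, t-BuOK, DME, MeOH (2 equiv), 0 → 40 °C
Reagents that add atoms: TosMIC (9) Cc1ccc(cc1)S(=O)(=O)C[N+]#[C-]
Why: Van Leusen reductive cyanation, which the strained cyclobutanone should undergo readily; the nitrile-bearing methine C8 forms as an epimer mixture that the key step corrects.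

Step 7
Reactants: 10 methyl 8-cyano-1,5,5-trimethyl-2-(triethylsilyloxy)bicyclo[4.1.1]oct-3-ene-7-carboxylate
Product: 12 7-acetyl-1,5,5-trimethyl-2-(triethylsilyloxy)bicyclo[4.1.1]oct-3-ene-8-carbonitrile (epimers at C7 and C8), via Weinreb amide 11 (not isolated)
Conditions: MeNH(OMe)·HCl, i-PrMgCl, THF, −20 °C; then MeMgBr, 0 °C → rt; aq. NH4Cl
Reagents that add atoms: methylmagnesium bromide C[Mg]Br; N,O-dimethylhydroxylamine hydrochloride CNOC.Cl (its atoms stay only in 11)
Why: Weinreb ketone synthesis run in one pot (magnesium amide aminolysis of the ester, then Grignard addition to the chelated amide), which should stop at the methyl ketone and leave the less electrophilic, partly deprotonated nitrile untouched.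

Step 8
Reactants: 12 7-acetyl-1,5,5-trimethyl-2-(triethylsilyloxy)bicyclo[4.1.1]oct-3-ene-8-carbonitrile
Product: 13 1-amino-9-(triethylsilyloxy)-3-demethyllongipina-1,7-dien-3-one
Conditions: t-BuOK (2.5 equiv), t-BuOH/THF, 0.01 M, 60 °C; aq. NH4Cl
Reagents that add atoms: none
Why: t-BuOK reversibly forms the methyl-ketone enolate (C2), which adds to the nitrile carbon (C1), and the imine anion tautomerises to the conjugated vinylogous amide, the thermodynamic sink; the closest known reactions are the base-mediated Thorpe-type cyclisation of 5-oxonitriles to 3-aminocyclohex-2-enones and the Claisen closure of cis-3-acetylcyclobutanecarboxylates to bicyclo[3.1.1]heptane-2,4-diones. The six-membered ring closes in a 6-exo-dig mode (enolate exocyclic) across the 1,3-positions of the cyclobutane. No new stereocentre is formed, but C4 and C11, left uncontrolled in steps 5 and 6, are set here: both epimerise through exocyclic enolate and keteniminate anions, and only the isomer with acetyl and nitrile on the cyclobutane face opposite the four-carbon bridge can close, so the ring geometry selects the configuration. The step needs C-attack at the nitrile in preference to intermolecular condensation (secured by dilution and the proximity of the 1,3-cis groups) and a lasting distinction between the two carbonyl-level carbons, which the nitrile nitrogen provides by staying on C1 while the oxygen stays on C3. Retro-Michael opening of the cyclobutane is not expected, because the exocyclic anion orbitals are orthogonal to the ring C–C bonds.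

Step 9
Reactants: 13 1-amino-9-(triethylsilyloxy)-3-demethyllongipina-1,7-dien-3-one
Product: 14 1-[bis(tert-butoxycarbonyl)amino]-9-(triethylsilyloxy)-3-demethyllongipina-1,7-dien-3-one
Conditions: Boc2O (3 equiv), DMAP (0.3 equiv), MeCN, rt
Reagents that add atoms: di-tert-butyl dicarbonate CC(C)(C)OC(=O)OC(=O)OC(C)(C)C
Why: Exhaustive N-acylation of the primary vinylogous amide removes both N–H protons and damps the nitrogen donation, so that the ring ketone can be reduced in the next step.

Step 10
Reactants: 14 1-[bis(tert-butoxycarbonyl)amino]-9-(triethylsilyloxy)-3-demethyllongipina-1,7-dien-3-one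
Product: 16 9-hydroxy-3-demethyllongipina-2,7-dien-1-one, via allylic alcohol 15 (not isolated)
Conditions: NaBH4, CeCl3·7H2O, MeOH, −20 °C; then 1 M HCl, THF, rt
Reagents that add atoms: water O (supplies the C1 carbonyl oxygen)
Why: Luche 1,2-reduction of the C3 ketone and then acid hydrolysis of the N-acyl enamine with loss of water (Stork–Danheiser-type 1,3-carbonyl transposition) should put the carbonyl on C1 and the double bond at C2=C3, while the acid also removes the triethylsilyl group.

Step 11
Reactants: 16 9-hydroxy-3-demethyllongipina-2,7-dien-1-one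
Product: 17 9-hydroxylongipin-7-en-1-one (C3 methyl anti to the C10 bridge)
Conditions: Me2CuLi (3 equiv, from MeLi and CuI), Et2O, −78 → −20 °C; aq. NH4Cl/NH3
Reagents that add atoms: lithium dimethylcuprate [Li+].C[Cu-]C (made from methyllithium [Li]C and CuI)
Why: Conjugate addition of the Gilman reagent; as with apoverbenone, the nucleophile should approach C3 from the side of the C5–H bridge, away from the C10 bridge whose methyl group points over the enone, which places the new methyl anti to C10 as required.

Step 12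
Reactants: 17 9-hydroxylongipin-7-en-1-one
Product: 18 9-acetoxylongipin-7-en-1-one
Conditions: Ac2O, DMAP, pyridine, CH2Cl2, rt
Reagents that add atoms: acetic anhydride CC(=O)OC(C)=O
Why: DMAP-catalysed acetylation of the hindered 9-hydroxyl installs the neighbouring group needed for step 14.

Step 13
Reactants: 18 9-acetoxylongipin-7-en-1-one
Product: 19 9-acetoxy-7,8-epoxylongipinan-1-one (epoxide anti to the 9-acetoxy group)
Conditions: dimethyldioxirane (acetone solution), CH2Cl2, 0 °C
Reagents that add atoms: dimethyldioxirane CC1(C)OO1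
Why: Epoxidation with dimethyldioxirane should occur on the alkene face anti to the allylic acetoxy group (steric and dipolar control), and the neutral oxidant avoids Baeyer–Villiger oxidation of the strained C1 ketone.

Step 14
Reactants: 19 9-acetoxy-7,8-epoxylongipinan-1-one
Product: 20 8-acetoxy-7,9-dihydroxylongipinan-1-one (8-O cis to 9-O and trans to 7-O)
Conditions: HClO4 (cat.), THF/H2O, 0 °C → rt
Reagents that add atoms: water O
Why: Acid-catalysed epoxide opening with anchimeric assistance (as in the Woodward cis-hydroxylation): the carbonyl oxygen of the 9-acetate attacks C8 from the rear of the epoxide to give a cis-fused acetoxonium ion, which water opens to the cis-8,9-diol monoacetate with the acetyl settling on the least hindered 8-oxygen, so that C8 is set by inversion and C7 keeps the epoxide oxygen.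

Step 15
Reactants: 20 8-acetoxy-7,9-dihydroxylongipinan-1-one; 21 angelic acid
Product: 22 8-acetoxy-7,9-bis(angeloyloxy)longipinan-1-one (CNP0197834.1)
Conditions: 21 (6 equiv), 2,4,6-trichlorobenzoyl chloride, Et3N, toluene, rt; then 20, toluene, 80 °C
Reagents that add atoms: angelic acid (21) C/C=C(/C)C(=O)O
Why: Yamaguchi-type esterification with the preformed mixed anhydride, a method that acylates hindered secondary alcohols with angelic acid without Z to E isomerisation, should esterify both neopentylic hydroxyls.

Compound list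
1 | eucarvone (2,6,6-trimethylcyclohepta-2,4-dien-1-one) | CC1=CC=CC(C)(C)CC1=O | starting material
2 | (S)-2,6,6-trimethylcyclohepta-2,4-dien-1-ol | O[C@H]1CC(C)(C)C=CC=C1C | intermediate
3 | (1S,2S,3R)-2,3-epoxy-2,6,6-trimethylcyclohept-4-en-1-ol, epoxide cis to OH | O[C@H]1CC(C)(C)C=C[C@H]2O[C@@]12C | intermediate
4 | (2R,3R)-2,3-epoxy-2,6,6-trimethylcyclohept-4-en-1-one | O=C1CC(C)(C)C=C[C@H]2O[C@@]12C | intermediate
5 | methyl bromoacetate | COC(=O)CBr | starting material
6 | methyl 2-[(2R,3R)-2,3-epoxy-2,6,6-trimethyl-1-oxocyclohept-4-en-7-yl]acetate, side chain trans to the epoxide oxygen | O=C1[C@H](CC(=O)OC)C(C)(C)C=C[C@H]2O[C@@]12C | intermediate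
7 | potassium 7-(methoxycarbonyl)-1,5,5-trimethyl-8-oxobicyclo[4.1.1]oct-3-en-2-olate, oxygen anti to C7, C7 epimers | C1=C[C@@H]([O-])[C@]2(C)C(C(=O)OC)[C@@H](C2=O)C1(C)C.[K+] | intermediate (not isolated)
8 | methyl 1,5,5-trimethyl-8-oxo-2-(triethylsilyloxy)bicyclo[4.1.1]oct-3-ene-7-carboxylate, silyloxy anti to C7, C7 epimers | C1=C[C@@H](O[Si](CC)(CC)CC)[C@]2(C)C(C(=O)OC)[C@@H](C2=O)C1(C)C | intermediate
9 | p-toluenesulfonylmethyl isocyanide (TosMIC) | Cc1ccc(cc1)S(=O)(=O)C[N+]#[C-] | starting material
10 | methyl 8-cyano-1,5,5-trimethyl-2-(triethylsilyloxy)bicyclo[4.1.1]oct-3-ene-7-carboxylate, epimers at C7 and C8 | C1=C[C@@H](O[Si](CC)(CC)CC)[C@]2(C)C(C(=O)OC)[C@@H](C2C#N)C1(C)C | intermediate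
11 | 8-cyano-N-methoxy-N,1,5,5-tetramethyl-2-(triethylsilyloxy)bicyclo[4.1.1]oct-3-ene-7-carboxamide, epimers at C7 and C8 | C1=C[C@@H](O[Si](CC)(CC)CC)[C@]2(C)C(C(=O)N(C)OC)[C@@H](C2C#N)C1(C)C | intermediate (not isolated)
12 | 7-acetyl-1,5,5-trimethyl-2-(triethylsilyloxy)bicyclo[4.1.1]oct-3-ene-8-carbonitrile, epimers at C7 and C8 | C1=C[C@@H](O[Si](CC)(CC)CC)[C@]2(C)C(C(C)=O)[C@@H](C2C#N)C1(C)C | intermediate
13 | 1-amino-9-(triethylsilyloxy)-3-demethyllongipina-1,7-dien-3-one | C1=C[C@@H](O[Si](CC)(CC)CC)[C@]2(C)[C@@H]3[C@@H]([C@H]2C(N)=CC3=O)C1(C)C | intermediate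
14 | 1-[bis(tert-butoxycarbonyl)amino]-9-(triethylsilyloxy)-3-demethyllongipina-1,7-dien-3-one | C1=C[C@@H](O[Si](CC)(CC)CC)[C@]2(C)[C@@H]3[C@@H]([C@H]2C(=CC3=O)N(C(=O)OC(C)(C)C)C(=O)OC(C)(C)C)C1(C)C | intermediate
15 | 1-[bis(tert-butoxycarbonyl)amino]-9-(triethylsilyloxy)-3-demethyllongipina-1,7-dien-3-ol, C3 epimers | C1=C[C@@H](O[Si](CC)(CC)CC)[C@]2(C)[C@@H]3[C@@H]([C@H]2C(=CC3O)N(C(=O)OC(C)(C)C)C(=O)OC(C)(C)C)C1(C)C | intermediate (not isolated)
16 | 9-hydroxy-3-demethyllongipina-2,7-dien-1-one | C1=C[C@@H](O)[C@]2(C)[C@@H]3[C@@H]([C@H]2C(=O)C=C3)C1(C)C | intermediate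
17 | 9-hydroxylongipin-7-en-1-one | C1=C[C@@H](O)[C@]2(C)[C@@H]3[C@@H]([C@H]2C(=O)C[C@H]3C)C1(C)C | intermediate
18 | 9-acetoxylongipin-7-en-1-one | C1=C[C@@H](OC(C)=O)[C@]2(C)[C@@H]3[C@@H]([C@H]2C(=O)C[C@H]3C)C1(C)C | intermediate
19 | 9-acetoxy-7,8-epoxylongipinan-1-one, epoxide anti to the acetoxy group | O1[C@@H]5[C@H]1[C@@H](OC(C)=O)[C@]2(C)[C@@H]3[C@@H]([C@H]2C(=O)C[C@H]3C)C5(C)C | intermediate
20 | 8-acetoxy-7,9-dihydroxylongipinan-1-one | O[C@@H]1[C@@H](OC(C)=O)[C@@H](O)[C@]2(C)[C@@H]3[C@@H]([C@H]2C(=O)C[C@H]3C)C1(C)C | intermediate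
21 | angelic acid [(Z)-2-methylbut-2-enoic acid] | C/C=C(/C)C(=O)O | starting material
22 | 8-acetoxy-7,9-bis(angeloyloxy)longipinan-1-one (CNP0197834.1) | C/C=C(/C)C(=O)O[C@@H]1[C@@H](OC(C)=O)[C@@H](OC(=O)/C(C)=C\C)[C@]2(C)[C@@H]3[C@@H]([C@H]2C(=O)C[C@H]3C)C1(C)C | target

Total step count: 15. Longest linear sequence: 15 steps (1 → 22).

Steps most likely to fail

Step 5. The 4-exo-tet closure may not compete: backside attack at the tertiary, ketone-flanked epoxide carbon is slow, the more acidic ketone α-position may hold the base in an unproductive enolate, and the strained bridged cyclobutanone may not form. The fallback uses the nitrile anion, the best precedented nucleophile for this ring size (Stork epoxynitrile cyclisation). It sets out from 4 and returns at 12, so that steps 5–7 are bypassed. Alkylation of 4 with bromoacetonitrile (LiHMDS) should give the cyanomethyl epoxy ketone F1. LiHMDS in benzene/THF should then close the cyclobutane to the hydroxy keto nitrile F2, which TESOTf/2,6-lutidine converts into the silyl ether F3. A Wittig reaction with Ph3P=CHOMe turns the cyclobutanone into the methyl enol ether F4. MeMgBr adds to the nitrile, and aqueous oxalic acid then unmasks both carbonyls to give the keto aldehyde F5. Finally, I2 in aqueous ammonia converts the aldehyde, and not the methyl ketone, into the nitrile 12.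

Step 8. The ring closure may stall: the added strain of the bicyclo[3.1.1] system may leave the equilibrium on the side of the open enolates, or intermolecular condensation may take over. The fallback is an irreversible, neutral intramolecular Blaise (Reformatsky-type) addition. It sets out from 12 and returns at 13. LiHMDS/TMSCl should give the kinetic silyl enol ether F6, and NBS the bromomethyl ketone F7. Activated zinc (THF, cat. TMSCl, reflux) then adds the zinc enolate to the nitrile, giving 13 after NH4Cl work-up. Isomers that cannot close are protonated back to 12 and recycled after base equilibration.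

Step 15. Acyl migration of the acetate from O8 to O9 during the slow acylation of the two hindered hydroxyls, followed by fast acylation of the freed 8-hydroxyl, would scramble the ester pattern; angelate to tiglate isomerisation is a second loss channel. The fallback installs the acetate last. It sets out from 20 and returns at 22. K2CO3/MeOH should give the triol F8, and TBSCl/imidazole should silylate only the least hindered 8-hydroxyl to give the silyl ether F9. Angelic anhydride with LiHMDS (THF, −20 °C) then gives the bis-angelate F10. HF·pyridine frees the 8-hydroxyl to give the alcohol F11, and Ac2O/DMAP acetylates it to 22.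

Further compounds
F1 | step 5 | (2R,3R)-7-(cyanomethyl)-2,3-epoxy-2,6,6-trimethylcyclohept-4-en-1-one, side chain trans to the epoxide oxygen | O=C1[C@H](CC#N)C(C)(C)C=C[C@H]2O[C@@]12C
F2 | step 5 | 2-hydroxy-1,5,5-trimethyl-8-oxobicyclo[4.1.1]oct-3-ene-7-carbonitrile, hydroxyl anti to C7, C7 epimers | C1=C[C@@H](O)[C@]2(C)C(C#N)[C@@H](C2=O)C1(C)C
F3 | step 5 | 1,5,5-trimethyl-8-oxo-2-(triethylsilyloxy)bicyclo[4.1.1]oct-3-ene-7-carbonitrile | C1=C[C@@H](O[Si](CC)(CC)CC)[C@]2(C)C(C#N)[C@@H](C2=O)C1(C)C
F4 | step 5 | 8-(methoxymethylidene)-1,5,5-trimethyl-2-(triethylsilyloxy)bicyclo[4.1.1]oct-3-ene-7-carbonitrile | C1=C[C@@H](O[Si](CC)(CC)CC)[C@]2(C)C(C#N)[C@@H](C2=COC)C1(C)C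
F5 | step 5 | 7-acetyl-1,5,5-trimethyl-2-(triethylsilyloxy)bicyclo[4.1.1]oct-3-ene-8-carbaldehyde, epimers at C7 and C8 | C1=C[C@@H](O[Si](CC)(CC)CC)[C@]2(C)C(C(C)=O)[C@@H](C2C=O)C1(C)C
F6 | step 8 | 1,5,5-trimethyl-2-(triethylsilyloxy)-7-[1-(trimethylsilyloxy)ethenyl]bicyclo[4.1.1]oct-3-ene-8-carbonitrile | C1=C[C@@H](O[Si](CC)(CC)CC)[C@]2(C)C(C(=C)O[Si](C)(C)C)[C@@H](C2C#N)C1(C)C
F7 | step 8 | 7-(bromoacetyl)-1,5,5-trimethyl-2-(triethylsilyloxy)bicyclo[4.1.1]oct-3-ene-8-carbonitrile | C1=C[C@@H](O[Si](CC)(CC)CC)[C@]2(C)C(C(=O)CBr)[C@@H](C2C#N)C1(C)C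
F8 | step 15 | 7,8,9-trihydroxylongipinan-1-one | O[C@@H]1[C@@H](O)[C@@H](O)[C@]2(C)[C@@H]3[C@@H]([C@H]2C(=O)C[C@H]3C)C1(C)C
F9 | step 15 | 8-(tert-butyldimethylsilyloxy)-7,9-dihydroxylongipinan-1-one | O[C@@H]1[C@@H](O[Si](C)(C)C(C)(C)C)[C@@H](O)[C@]2(C)[C@@H]3[C@@H]([C@H]2C(=O)C[C@H]3C)C1(C)C
F10 | step 15 | 7,9-bis(angeloyloxy)-8-(tert-butyldimethylsilyloxy)longipinan-1-one | C/C=C(/C)C(=O)O[C@@H]1[C@@H](O[Si](C)(C)C(C)(C)C)[C@@H](OC(=O)/C(C)=C\C)[C@]2(C)[C@@H]3[C@@H]([C@H]2C(=O)C[C@H]3C)C1(C)C
F11 | step 15 | 7,9-bis(angeloyloxy)-8-hydroxylongipinan-1-one | C/C=C(/C)C(=O)O[C@@H]1[C@@H](O)[C@@H](OC(=O)/C(C)=C\C)[C@]2(C)[C@@H]3[C@@H]([C@H]2C(=O)C[C@H]3C)C1(C)C
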